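Scirpusin C is disconnected at the C2–C3 bond of its dihydrofuran (ring B). C3 is a diarylmethine held between benzo ring A and resorcinol ring D, and C2 is an O1-bound benzylic methine carrying pyrogallol ring C. A diaryl carbene at C3 therefore stands 1,5 to the O–CH2 carbon of a ring C benzyl ether on O1. One rhodium-catalysed C–H insertion closes ring B, forms C2–C3 and sets both stereocentres. The precursor is a perbenzylated ring A/ring D diaryldiazomethane with a silyloxymethyl handle at C4, which later carries styryl ring E by olefination after C2 is epimerised to trans.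

Key step: step 13

Numbering: dihydrobenzofuran positions O1, C2, C3, C3a, C4–C7, C7a; ring A = benzo ring, ring B = dihydrofuran, ring C = aryl on C2, ring D = aryl on C3, ring E = styryl aryl.

Assumption: Rh2(S-PTAD)4, dirhodium tetrakis[(S)-(1-adamantyl)(N-phthalimido)acetate], is taken to give the (2R,3S) cis product; if a trial run shows the opposite sense of induction, the commercial enantiomer Rh2(R-PTAD)4 is used with no other change.

Step 1
Reactants: 1 methyl gallate
Product: 2 methyl 3,4,5-tris(benzyloxy)benzoate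
Conditions: BnBr, K2CO3, DMF, 60 °C
Reagents that add atoms: benzyl bromide, BrCc1ccccc1
Why: Williamson etherification of the three acidic phenols with a reactive benzylic halide under carbonate base is exhaustive and leaves the ester untouched.

Step 2
Reactants: 2 methyl 3,4,5-tris(benzyloxy)benzoate
Product: 3 3,4,5-tris(benzyloxy)benzyl alcohol
Conditions: LiAlH4, THF, 0 °C; then H2O
Reagents that add atoms: none
Why: Hydride reduction of the aryl ester with LiAlH4 gives the primary benzylic alcohol, aryl benzyl ethers being inert to the reagent.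

Step 3
Reactants: 3 3,4,5-tris(benzyloxy)benzyl alcohol
Product: 4 triisopropyl{[3,4,5-tris(benzyloxy)benzyl]oxy}silane
Conditions: TIPSCl, imidazole, DMF, rt
Reagents that add atoms: triisopropylsilyl chloride, CC(C)[Si](Cl)(C(C)C)C(C)C
Why: Imidazole-promoted silylation of the unhindered primary alcohol installs a triisopropylsilyl ether that tolerates the later organometallic and hot hydrazine steps and whose bulk keeps the C4 oxygen away from the carbene.

Step 4
Reactants: 4 triisopropyl{[3,4,5-tris(benzyloxy)benzyl]oxy}silane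
Product: 5 {[2-bromo-3,4,5-tris(benzyloxy)benzyl]oxy}triisopropylsilane
Conditions: NBS (1.0 equiv), MeCN, 0 °C to rt
Reagents that add atoms: N-bromosuccinimide, O=C1CCC(=O)N1Br
Why: Electrophilic aromatic bromination of the trialkoxy-activated ring can only occur at the two equivalent free positions, so one equivalent of NBS should give a single monobromide.

Step 5
Reactants: 5 {[2-bromo-3,4,5-tris(benzyloxy)benzyl]oxy}triisopropylsilane
Product: 7 2,3,4-tris(benzyloxy)-6-[(triisopropylsilyloxy)methyl]benzaldehyde, via aryllithium 6 (not isolated)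
Conditions: n-BuLi, THF, −78 °C; DMF, −78 to 0 °C; then H2O
Reagents that add atoms: N,N-dimethylformamide, CN(C)C=O
Why: Bromine–lithium exchange is faster at −78 °C than deprotonation of the benzyl ethers, and formylation of the aryllithium with DMF (Bouveault aldehyde synthesis) places the carbon that becomes C3 next to the oxygen that becomes O1.

Step 6
Reactants: 7 2,3,4-tris(benzyloxy)-6-[(triisopropylsilyloxy)methyl]benzaldehyde
Product: 8 3,4-bis(benzyloxy)-2-hydroxy-6-[(triisopropylsilyloxy)methyl]benzaldehyde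
Conditions: MgBr2·OEt2, toluene/Et2O, 80 °C; then H2O
Reagents that add atoms: none
Why: Magnesium chelated between the aldehyde oxygen and the neighbouring ether oxygen activates only that benzyl ether toward bromide attack (chelation-controlled selective ortho-debenzylation), so the two remote benzyl ethers and the silyl ether are kept.

Step 7
Reactants: 3 3,4,5-tris(benzyloxy)benzyl alcohol
Product: 9 3,4,5-tris(benzyloxy)benzyl bromide
Conditions: PBr3, CH2Cl2, 0 °C
Reagents that add atoms: phosphorus tribromide, BrP(Br)Br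
Why: PBr3 converts the electron-rich primary benzylic alcohol into the bromide by the standard alcohol-to-bromide substitution without touching the aryl ethers.

Step 8
Reactants: 8 3,4-bis(benzyloxy)-2-hydroxy-6-[(triisopropylsilyloxy)methyl]benzaldehyde; 9 3,4,5-tris(benzyloxy)benzyl bromide
Product: 10 3,4-bis(benzyloxy)-2-{[3,4,5-tris(benzyloxy)benzyl]oxy}-6-[(triisopropylsilyloxy)methyl]benzaldehyde
Conditions: K2CO3, DMF, 50 °C
Reagents that add atoms: none
Why: Williamson etherification of the salicylaldehyde phenoxide with the benzylic bromide installs the ring C benzyl ether whose O–CH2 carbon becomes C2.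

Step 9
Reactants: 11 5-bromoresorcinol
Product: 12 1,3-bis(benzyloxy)-5-bromobenzene
Conditions: BnBr, K2CO3, DMF, 50 °C
Reagents that add atoms: benzyl bromide, BrCc1ccccc1
Why: Double Williamson etherification protects both ring D phenols as benzyl ethers, so that all rings share one protecting group for a single final deprotection.

Step 10
Reactants: 12 1,3-bis(benzyloxy)-5-bromobenzene; 10 3,4-bis(benzyloxy)-2-{[3,4,5-tris(benzyloxy)benzyl]oxy}-6-[(triisopropylsilyloxy)methyl]benzaldehyde
Product: 14 racemic [3,5-bis(benzyloxy)phenyl](3,4-bis(benzyloxy)-2-{[3,4,5-tris(benzyloxy)benzyl]oxy}-6-[(triisopropylsilyloxy)methyl]phenyl)methanol, via Grignard reagent 13 (not isolated)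
Conditions: 12, Mg, THF, reflux; then 10, THF, 0 °C to rt; then H2O
Reagents that add atoms: none
Why: Magnesium insertion into the aryl bromide and 1,2-addition of the aryl Grignard reagent to the aldehyde join ring D to the future C3; the carbinol centre forms as a racemate and is erased in the next step.

Step 11
Reactants: 14 racemic diarylmethanol
Product: 15 [3,5-bis(benzyloxy)phenyl](3,4-bis(benzyloxy)-2-{[3,4,5-tris(benzyloxy)benzyl]oxy}-6-[(triisopropylsilyloxy)methyl]phenyl)methanone
Conditions: Dess–Martin periodinane, CH2Cl2, rt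
Reagents that add atoms: none
Why: Dess–Martin oxidation converts the doubly benzylic secondary alcohol into the diaryl ketone under near-neutral conditions that spare silyl and benzyl ethers.

Step 12
Reactants: 15 diaryl ketone
Product: 16 hydrazone of ketone 15 (E/Z mixture)
Conditions: N2H4 (anhydrous, large excess), AcOH (cat.), EtOH, sealed tube, 110 °C
Reagents that add atoms: hydrazine, NN
Why: Acid-catalysed condensation with a large excess of hydrazine at elevated temperature drives hydrazone formation at the di-ortho-substituted carbonyl while the excess suppresses azine formation, and the C=N geometry is of no consequence.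

Step 13
Reactants: 16 hydrazone of ketone 15
Product: 18 triisopropyl{[(2R,3S)-6,7-bis(benzyloxy)-3-[3,5-bis(benzyloxy)phenyl]-2-[3,4,5-tris(benzyloxy)phenyl]-2,3-dihydrobenzofuran-4-yl]methoxy}silane (cis), via diaryldiazomethane 17 (not isolated)
Conditions: MnO2 (activated, excess), CH2Cl2, 0 °C; filter through Celite; slow addition to Rh2(S-PTAD)4 (1 mol %), CH2Cl2, −20 to 0 °C
Reagents that add atoms: none
Why: MnO2 dehydrogenates the hydrazone to the diaryldiazomethane, from which Rh2(S-PTAD)4 expels N2 to give a donor/donor rhodium carbene; its carbon (C3) takes the hydrogen of the O1–CH2 group in a concerted, hydride-transfer-like three-centre transition state while the C2–C3 bond forms. The closest known reaction type is the enantioselective intramolecular C–H insertion of donor/donor dirhodium carbenes into benzylic ether C–H bonds, which gives cis-2,3-diaryl-2,3-dihydrobenzofurans. Ring B closes as a five-membered ring by 1,5-insertion, the carbene carbon and the C–H carbon being tethered through C3a, C7a and O1. C3 (S) is set by the chiral carboxylate pocket of the catalyst, which decides the carbene face that meets the C–H bond, and C2 (R) follows from the compact transition state that places ring C and ring D cis under kinetic control; C2 is corrected in step 14. The step needs site selectivity for the ring C O–CH2 group and chemoselectivity over azine or ylide formation: that C–H bond is doubly activated by O1 and by electron-rich ring C, the carbene has no β-hydrogen, the C7 benzyl ether cannot reach C3, and the C4 CH2O group could only close a four-membered ring while its oxygen is shielded by the triisopropylsilyl group. Slow addition of the diazo solution to the catalyst keeps its stationary concentration, and with it azine formation, low.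

Step 14
Reactants: 18 (2R,3S)-cis-dihydrobenzofuran
Product: 19 triisopropyl{[(2S,3S)-6,7-bis(benzyloxy)-3-[3,5-bis(benzyloxy)phenyl]-2-[3,4,5-tris(benzyloxy)phenyl]-2,3-dihydrobenzofuran-4-yl]methoxy}silane (trans)
Conditions: CF3CO2H (10 equiv), CH2Cl2, 0 °C to rt
Reagents that add atoms: none
Why: Protonation of O1 and reversible heterolysis of the C2–O1 bond give a benzylic cation stabilised by the para-benzyloxy group of ring C (acid-catalysed SN1-type epimerisation), and reclosure should funnel the material to the thermodynamically preferred trans isomer while C3 keeps its S configuration and the silyl ether keeps the C4 oxygen from capturing the cation.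

Step 15
Reactants: 19 (2S,3S)-trans silyl ether
Product: 20 [(2S,3S)-6,7-bis(benzyloxy)-3-[3,5-bis(benzyloxy)phenyl]-2-[3,4,5-tris(benzyloxy)phenyl]-2,3-dihydrobenzofuran-4-yl]methanol
Conditions: TBAF, THF, 0 °C to rt
Reagents that add atoms: none
Why: Fluoride-induced desilylation frees the primary benzylic alcohol under basic conditions in which ring B, lacking a free phenol, cannot open.

Step 16
Reactants: 20 trans benzylic alcohol
Product: 21 (2S,3S)-6,7-bis(benzyloxy)-3-[3,5-bis(benzyloxy)phenyl]-2-[3,4,5-tris(benzyloxy)phenyl]-2,3-dihydrobenzofuran-4-carbaldehyde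
Conditions: Dess–Martin periodinane, CH2Cl2, rt
Reagents that add atoms: none
Why: Dess–Martin oxidation of the primary benzylic alcohol stops at the aldehyde and is mild enough to leave both benzylic stereocentres untouched.

Step 17
Reactants: 22 3,5-bis(benzyloxy)benzyl bromide
Product: 23 diethyl [3,5-bis(benzyloxy)benzyl]phosphonate
Conditions: P(OEt)3, neat, 140 °C
Reagents that add atoms: triethyl phosphite, CCOP(OCC)OCC
Why: Michaelis–Arbuzov reaction of the primary benzylic bromide with triethyl phosphite gives the phosphonate while bromoethane distils off.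

Step 18
Reactants: 21 trans C4 aldehyde; 23 diethyl [3,5-bis(benzyloxy)benzyl]phosphonate
Product: 24 nona-O-benzylscirpusin C, (2S,3S)-6,7-bis(benzyloxy)-3-[3,5-bis(benzyloxy)phenyl]-4-[(E)-2-(3,5-bis(benzyloxy)phenyl)ethenyl]-2-[3,4,5-tris(benzyloxy)phenyl]-2,3-dihydrobenzofuran
Conditions: 23, KOt-Bu, THF, 0 °C; then 21, 0 °C to rt
Reagents that add atoms: none
Why: Horner–Wadsworth–Emmons olefination of the aryl aldehyde with the preformed benzylphosphonate anion should give the E-stilbene, and the absence of free base protects the C3–H next to the formyl-bearing ring.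

Step 19
Reactants: 24 nona-O-benzylscirpusin C
Product: 25 scirpusin C
Conditions: BCl3, pentamethylbenzene, CH2Cl2, −78 °C; then MeOH, H2O
Reagents that add atoms: none
Why: BCl3 cleaves aryl benzyl ethers at −78 °C while pentamethylbenzene captures the benzyl cations by Friedel–Crafts alkylation (non-reductive debenzylation), so the stilbene double bond is not reduced and the low temperature should keep ring B and both stereocentres intact.

Compound list
1 | methyl gallate | COC(=O)c1cc(O)c(O)c(O)c1 | starting material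
2 | methyl 3,4,5-tris(benzyloxy)benzoate | COC(=O)c1cc(OCc2ccccc2)c(OCc2ccccc2)c(OCc2ccccc2)c1 | intermediate
3 | 3,4,5-tris(benzyloxy)benzyl alcohol | OCc1cc(OCc2ccccc2)c(OCc2ccccc2)c(OCc2ccccc2)c1 | intermediate
4 | triisopropyl{[3,4,5-tris(benzyloxy)benzyl]oxy}silane | CC(C)[Si](C(C)C)(C(C)C)OCc1cc(OCc2ccccc2)c(OCc2ccccc2)c(OCc2ccccc2)c1 | intermediate
5 | {[2-bromo-3,4,5-tris(benzyloxy)benzyl]oxy}triisopropylsilane | CC(C)[Si](C(C)C)(C(C)C)OCc1cc(OCc2ccccc2)c(OCc2ccccc2)c(OCc2ccccc2)c1Br | intermediate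
6 | {2,3,4-tris(benzyloxy)-6-[(triisopropylsilyloxy)methyl]phenyl}lithium | [Li]c1c(CO[Si](C(C)C)(C(C)C)C(C)C)cc(OCc2ccccc2)c(OCc2ccccc2)c1OCc1ccccc1 | intermediate (not isolated)
7 | 2,3,4-tris(benzyloxy)-6-[(triisopropylsilyloxy)methyl]benzaldehyde | O=Cc1c(CO[Si](C(C)C)(C(C)C)C(C)C)cc(OCc2ccccc2)c(OCc2ccccc2)c1OCc1ccccc1 | intermediate
8 | 3,4-bis(benzyloxy)-2-hydroxy-6-[(triisopropylsilyloxy)methyl]benzaldehyde (ring A salicylaldehyde) | O=Cc1c(CO[Si](C(C)C)(C(C)C)C(C)C)cc(OCc2ccccc2)c(OCc2ccccc2)c1O | intermediate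
9 | 3,4,5-tris(benzyloxy)benzyl bromide (ring C) | BrCc1cc(OCc2ccccc2)c(OCc2ccccc2)c(OCc2ccccc2)c1 | intermediate
10 | 3,4-bis(benzyloxy)-2-{[3,4,5-tris(benzyloxy)benzyl]oxy}-6-[(triisopropylsilyloxy)methyl]benzaldehyde | O=Cc1c(CO[Si](C(C)C)(C(C)C)C(C)C)cc(OCc2ccccc2)c(OCc2ccccc2)c1OCc1cc(OCc2ccccc2)c(OCc2ccccc2)c(OCc2ccccc2)c1 | intermediate
11 | 5-bromoresorcinol | Oc1cc(O)cc(Br)c1 | starting material
12 | 1,3-bis(benzyloxy)-5-bromobenzene (ring D) | Brc1cc(OCc2ccccc2)cc(OCc2ccccc2)c1 | intermediate
13 | [3,5-bis(benzyloxy)phenyl]magnesium bromide | Br[Mg]c1cc(OCc2ccccc2)cc(OCc2ccccc2)c1 | intermediate (not isolated)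
14 | racemic diarylmethanol from 10 and 13 | OC(c1cc(OCc2ccccc2)cc(OCc2ccccc2)c1)c1c(CO[Si](C(C)C)(C(C)C)C(C)C)cc(OCc2ccccc2)c(OCc2ccccc2)c1OCc1cc(OCc2ccccc2)c(OCc2ccccc2)c(OCc2ccccc2)c1 | intermediate
15 | diaryl ketone (ring A/ring D methanone) | O=C(c1cc(OCc2ccccc2)cc(OCc2ccccc2)c1)c1c(CO[Si](C(C)C)(C(C)C)C(C)C)cc(OCc2ccccc2)c(OCc2ccccc2)c1OCc1cc(OCc2ccccc2)c(OCc2ccccc2)c(OCc2ccccc2)c1 | intermediate
16 | hydrazone of ketone 15 (E/Z mixture) | NN=C(c1cc(OCc2ccccc2)cc(OCc2ccccc2)c1)c1c(CO[Si](C(C)C)(C(C)C)C(C)C)cc(OCc2ccccc2)c(OCc2ccccc2)c1OCc1cc(OCc2ccccc2)c(OCc2ccccc2)c(OCc2ccccc2)c1 | intermediate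
17 | diaryldiazomethane (key-step precursor) | [N-]=[N+]=C(c1cc(OCc2ccccc2)cc(OCc2ccccc2)c1)c1c(CO[Si](C(C)C)(C(C)C)C(C)C)cc(OCc2ccccc2)c(OCc2ccccc2)c1OCc1cc(OCc2ccccc2)c(OCc2ccccc2)c(OCc2ccccc2)c1 | intermediate (not isolated)
18 | (2R,3S)-cis-2,3-diaryl-2,3-dihydrobenzofuran, C4 CH2OTIPS | CC(C)[Si](C(C)C)(C(C)C)OCc1cc(OCc3ccccc3)c(OCc3ccccc3)c2c1[C@H](c3cc(OCc4ccccc4)cc(OCc4ccccc4)c3)[C@H](c3cc(OCc4ccccc4)c(OCc4ccccc4)c(OCc4ccccc4)c3)O2 | intermediate
19 | (2S,3S)-trans-2,3-diaryl-2,3-dihydrobenzofuran, C4 CH2OTIPS | CC(C)[Si](C(C)C)(C(C)C)OCc1cc(OCc3ccccc3)c(OCc3ccccc3)c2c1[C@H](c3cc(OCc4ccccc4)cc(OCc4ccccc4)c3)[C@@H](c3cc(OCc4ccccc4)c(OCc4ccccc4)c(OCc4ccccc4)c3)O2 | intermediate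
20 | (2S,3S)-trans C4 hydroxymethyl compound | OCc1cc(OCc3ccccc3)c(OCc3ccccc3)c2c1[C@H](c3cc(OCc4ccccc4)cc(OCc4ccccc4)c3)[C@@H](c3cc(OCc4ccccc4)c(OCc4ccccc4)c(OCc4ccccc4)c3)O2 | intermediate
21 | (2S,3S)-trans C4 carbaldehyde | O=Cc1cc(OCc3ccccc3)c(OCc3ccccc3)c2c1[C@H](c3cc(OCc4ccccc4)cc(OCc4ccccc4)c3)[C@@H](c3cc(OCc4ccccc4)c(OCc4ccccc4)c(OCc4ccccc4)c3)O2 | intermediate
22 | 3,5-bis(benzyloxy)benzyl bromide (ring E) | BrCc1cc(OCc2ccccc2)cc(OCc2ccccc2)c1 | starting material
23 | diethyl [3,5-bis(benzyloxy)benzyl]phosphonate | CCOP(=O)(Cc1cc(OCc2ccccc2)cc(OCc2ccccc2)c1)OCC | intermediate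
24 | nona-O-benzylscirpusin C, (2S,3S), E-alkene | c1ccccc1COc1cc(OCc2ccccc2)cc(/C=C/c2cc(OCc4ccccc4)c(OCc4ccccc4)c3c2[C@H](c2cc(OCc4ccccc4)cc(OCc4ccccc4)c2)[C@@H](c2cc(OCc4ccccc4)c(OCc4ccccc4)c(OCc4ccccc4)c2)O3)c1 | intermediate
25 | scirpusin C, (2S,3S), E-alkene | Oc1cc(O)cc(/C=C/c2cc(O)c(O)c3c2[C@H](c2cc(O)cc(O)c2)[C@@H](c2cc(O)c(O)c(O)c2)O3)c1 | target

Total step count: 19. Longest linear sequence: 16 steps (1, 2, 3, 4, 5, 6, 8, 10, 11, 12, 13, 14, 15, 16, 18, 19).

Steps most likely to fail

Step 13. The carbene may be diverted into azine or oxygen-ylide pathways before it reaches the C–H bond, or the two faces of the doubly ortho-flanked carbene may be poorly discriminated, so that C3 forms with low enantiopurity. The fallback builds ring B by a formal [4+1] annulation of an ortho-quinone methide with a sulfur ylide, which forms C2–C3 and C2–O1 and gives the trans isomer directly. It sets out from salicylaldehyde 8 and rejoins the route at 19, bypassing steps 8 and 10–14. Aldehyde 8 is treated with an excess of Grignard reagent 13 (THF, 0 °C) to give the ortho-hydroxy diarylmethanol F1, which p-toluenesulfinic acid in CH2Cl2 converts into the α-tosylbenzyl phenol F2. Bromide 9 and tetrahydrothiophene give the benzylic tetrahydrothiophenium bromide F3. Cs2CO3 in CH2Cl2 eliminates sulfinate from F2 to the ortho-quinone methide and deprotonates F3 to the ylide. Conjugate addition and ring closure by phenoxide displacement of tetrahydrothiophene should give the trans-dihydrobenzofuran as a racemate, that is 19 together with its (2R,3R) antipode F4. Preparative HPLC on a chiral stationary phase then supplies 19.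

Step 12. Condensation at the di-ortho-substituted carbonyl may stay incomplete, with azine formation or slow loss of the silyl ether on prolonged heating. The fallback makes the aryl–C(=N) bond by addition to a nitrile and reaches the hydrazone by transimination instead of ketone condensation. It sets out from aldehyde 10 and rejoins the route at 16, replacing steps 10–12. Aldehyde 10 with NH2OH·HCl and pyridine gives the aldoxime F5, which MsCl/Et3N dehydrates to the benzonitrile F6. Grignard reagent 13 (CuBr cat., THF/toluene, reflux, then anhydrous MeOH) adds to give the N–H ketimine F7. Hydrazine hydrate with catalytic AcOH in EtOH exchanges NH for N–NH2 with loss of ammonia to give 16.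

Step 19. Lewis-acid ionisation of the C2–O1 bond during the ninefold ether cleavage may be followed by capture of the benzylic cation by the stilbene double bond or by the scavenger. The fallback switches the protecting groups before the stilbene exists, so that the last step is a fluoride desilylation. It sets out from aldehyde 21 and phosphonate 23 and ends at target 25, replacing steps 18 and 19. Aldehyde 21 is debenzylated with BCl3/pentamethylbenzene (CH2Cl2, −78 °C) to the heptahydroxy aldehyde F8, which TBSCl/imidazole in DMF converts into the hepta-silyl ether F9. Phosphonate 23 is hydrogenolysed (H2, Pd/C, EtOAc) to diethyl (3,5-dihydroxybenzyl)phosphonate F10 and silylated to the bis-silyl ether phosphonate F11. Horner–Wadsworth–Emmons olefination of F9 with the sodium salt of F11 (NaH, THF, 0 °C) should give nona-O-(tert-butyldimethylsilyl)scirpusin C F12, and Et3N·3HF in THF releases 25.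

Further compounds
F1 | step 13 | [3,5-bis(benzyloxy)phenyl]{3,4-bis(benzyloxy)-2-hydroxy-6-[(triisopropylsilyloxy)methyl]phenyl}methanol (racemic) | OC(c1cc(OCc2ccccc2)cc(OCc2ccccc2)c1)c1c(CO[Si](C(C)C)(C(C)C)C(C)C)cc(OCc2ccccc2)c(OCc2ccccc2)c1O
F2 | step 13 | 2-{[3,5-bis(benzyloxy)phenyl](tosyl)methyl}-5,6-bis(benzyloxy)-3-[(triisopropylsilyloxy)methyl]phenol (racemic) | Cc1ccc(cc1)S(=O)(=O)C(c1cc(OCc2ccccc2)cc(OCc2ccccc2)c1)c1c(CO[Si](C(C)C)(C(C)C)C(C)C)cc(OCc2ccccc2)c(OCc2ccccc2)c1O
F3 | step 13 | 1-[3,4,5-tris(benzyloxy)benzyl]tetrahydrothiophenium bromide | [Br-].C1CC[S+](C1)Cc1cc(OCc2ccccc2)c(OCc2ccccc2)c(OCc2ccccc2)c1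
F4 | step 13 | (2R,3R) antipode of 19 | CC(C)[Si](C(C)C)(C(C)C)OCc1cc(OCc3ccccc3)c(OCc3ccccc3)c2c1[C@@H](c3cc(OCc4ccccc4)cc(OCc4ccccc4)c3)[C@H](c3cc(OCc4ccccc4)c(OCc4ccccc4)c(OCc4ccccc4)c3)O2
F5 | step 12 | oxime of aldehyde 10 (E/Z mixture) | ON=Cc1c(CO[Si](C(C)C)(C(C)C)C(C)C)cc(OCc2ccccc2)c(OCc2ccccc2)c1OCc1cc(OCc2ccccc2)c(OCc2ccccc2)c(OCc2ccccc2)c1
F6 | step 12 | 3,4-bis(benzyloxy)-2-{[3,4,5-tris(benzyloxy)benzyl]oxy}-6-[(triisopropylsilyloxy)methyl]benzonitrile | N#Cc1c(CO[Si](C(C)C)(C(C)C)C(C)C)cc(OCc2ccccc2)c(OCc2ccccc2)c1OCc1cc(OCc2ccccc2)c(OCc2ccccc2)c(OCc2ccccc2)c1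
F7 | step 12 | N–H ketimine corresponding to ketone 15 | N=C(c1cc(OCc2ccccc2)cc(OCc2ccccc2)c1)c1c(CO[Si](C(C)C)(C(C)C)C(C)C)cc(OCc2ccccc2)c(OCc2ccccc2)c1OCc1cc(OCc2ccccc2)c(OCc2ccccc2)c(OCc2ccccc2)c1
F8 | step 19 | (2S,3S)-3-(3,5-dihydroxyphenyl)-6,7-dihydroxy-2-(3,4,5-trihydroxyphenyl)-2,3-dihydrobenzofuran-4-carbaldehyde | O=Cc1cc(O)c(O)c2c1[C@H](c1cc(O)cc(O)c1)[C@@H](c1cc(O)c(O)c(O)c1)O2
F9 | step 19 | hepta-O-(tert-butyldimethylsilyl) ether of F8 | O=Cc1cc(O[Si](C)(C)C(C)(C)C)c(O[Si](C)(C)C(C)(C)C)c2c1[C@H](c1cc(O[Si](C)(C)C(C)(C)C)cc(O[Si](C)(C)C(C)(C)C)c1)[C@@H](c1cc(O[Si](C)(C)C(C)(C)C)c(O[Si](C)(C)C(C)(C)C)c(O[Si](C)(C)C(C)(C)C)c1)O2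
F10 | step 19 | diethyl (3,5-dihydroxybenzyl)phosphonate | CCOP(=O)(Cc1cc(O)cc(O)c1)OCC
F11 | step 19 | diethyl [3,5-bis(tert-butyldimethylsilyloxy)benzyl]phosphonate | CCOP(=O)(Cc1cc(O[Si](C)(C)C(C)(C)C)cc(O[Si](C)(C)C(C)(C)C)c1)OCC
F12 | step 19 | nona-O-(tert-butyldimethylsilyl)scirpusin C, (2S,3S), E-alkene | CC(C)(C)[Si](C)(C)Oc1cc(O[Si](C)(C)C(C)(C)C)cc(/C=C/c2cc(O[Si](C)(C)C(C)(C)C)c(O[Si](C)(C)C(C)(C)C)c3c2[C@H](c2cc(O[Si](C)(C)C(C)(C)C)cc(O[Si](C)(C)C(C)(C)C)c2)[C@@H](c2cc(O[Si](C)(C)C(C)(C)C)c(O[Si](C)(C)C(C)(C)C)c(O[Si](C)(C)C(C)(C)C)c2)O3)c1
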